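## Structural features

Asterelin A is an achiral macrocyclic bis(bibenzyl): four benzene rings A–D are held in an 18-membered ring by two CH2CH2 bridges, one diaryl ether oxygen and one direct aryl–aryl bond. Rings A and B are fused through a furan into a dibenzofuran, in which C9a–C9b is the biaryl bond and O5 joins C4a to C5a. Ring A carries the free OH at C3 and the bridge to ring D at C1, the carbon next to C9b; ring B carries the bridge to ring C at C7, para to C9a. Ring D is para-disubstituted and bound through oxygen to ring C, whose OH is ortho to that ether oxygen and para to its own bridge. There are no stereocentres, so none stand next to each other; the sensitive sites are the two free phenols (oxidation) and the four benzylic methylenes. The real difficulty is the C9a–C9b bond: it is flanked by the C1 bridge and lies inside a strained 18-membered ring, and the 1,3,7-pattern of the dibenzofuran has to be fixed without ambiguity. The feature that is used is that C9a–C9b and O5–C4a sit on neighbouring atoms of ring A, as in a benzofuran formed from an O-aryl ketoxime, while the oxygens at C3 and C4a and the carbon substituent at C1 map onto C3, C1 and C5 of a 5-substituted cyclohexane-1,3-dione.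

## Logic of the disconnections

**20 to 19.** The two aryl O–CH3 bonds are cut. Methyl is the one phenol mask that passes LDA, trifluoroacetic anhydride and DDQ, and the ring A methyl is the enol-ether methyl that steers the key step, so no separate protecting-group step is spent. The demand is that BBr3 spares the diaryl ether and the furan, which sp2–O–sp2 bonds do.

**19 to 18.** Hydrogen is put back on C1 and C2. Ring A at the dihydro level is what the sigmatropic step delivers, and the stereocentre at C1 is only temporary. The oxidant must take the electron-rich dienol ether faster than any benzylic methylene.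

**18 to 14.** C9a–C9b and O5–C4a are cut and the ring B oxygen is placed on nitrogen at C4a. This turns the hindered biaryl bond into the product of a [3,3] shift of an O-aryl oxime ether and opens the 18-membered ring to a relaxed 20-membered one, passing through 15, 16 and 17. The forward step needs the enamide at C6 of the cyclohexenone (future C9b) and attack on the ring B ortho carbon para to the bridge.

**14 to 13.** The C=N bond is cut. Macrocyclization becomes a reversible condensation under dilution. The demand is 1,2-addition at the vinylogous-ester carbonyl and the E geometry (N–O syn to the C6 methylene).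

**13 to 12.** The aryl O–N bond is cut. Nitrogen enters last because the N–O bond would not survive hydrogenation. The demand is selective amination of one phenoxide in the presence of the vinylogous ester.

**12 to 11.** The enol-ether O–CH3 bond is cut. The dione is masked before any aryloxyamine exists. A free dione would be aminated at its enolate and would condense to an N-aryloxy enaminone whose enamine carbon is C2, the wrong carbon for the rearrangement. The enol ether makes C2 vinylic and leaves C6 as the only sp3 alpha-carbon. Because the dione is symmetric, only one constitutional enol ether can form.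

**11 to 9 (through 10).** Hydrogen is removed: ring A goes back to a resorcinol, both bridges to stilbenes, and the three phenols to benzyl ethers. One reductive operation then does all of it. The demand is that the reduction of ring A stops at the dione and leaves the other rings alone.

**9 to 6 and 8; 8 to 7.** The C=C of the A–D bridge is cut (Wittig), giving a benzylic phosphonium salt from a commercial bromide and an aldehyde.

**6 to 4 and 5.** The diaryl ether C–O bond on the ring D side is cut (SNAr). The formyl group of 5 activates the fluoride and is the handle for the next olefination. Because ring C has already been olefinated, no dialdehyde has to be differentiated.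

**4 to 2 and 3; 2 to 1.** The C=C of the B–C bridge is cut (Wittig). Benzyl on ring B needs no orthogonality, since the only free phenol at the SNAr stage is the one on ring C.

## Other disconnections considered

**Alternative 1:** The cut is the diaryl ether bond between the ring D oxygen and ring C. Forward, the seco bis-halophenol A2 is oxidized at the anode in methanol (or with Tl(NO3)3, trivalent thallium) and then reduced with zinc. The dichlorophenol oxygen of ring D attacks a bromine-bearing ortho carbon of the oxidized ring C and closes the 18-membered ring as A1.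
- In its favour: the reaction type is established for macrocyclic diaryl ethers, needs no activating carbonyl, and releases the ring C phenol free. On precedent of the key step it is the better of the two plans.
- Against it here: A2 already contains the complete 1,3,7-trisubstituted dibenzofuran, so the hindered C9a–C9b bond is moved into fragment synthesis and not solved. The electron-rich methoxydibenzofuran can be oxidized in the same potential window as the dibromophenol, the choice between the two halophenols rests on a small difference, and four halogens must be introduced and three removed again.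
- Comparison: in structure it is the equal of the chosen plan, since both form a key bond and the macrocycle around one event. In mechanism it is an ionic oxidation with a selectivity problem, against a pericyclic step with none of that kind but without precedent. In step economy it is longer, because of halogenation, dehalogenation and a separate dibenzofuran synthesis.

**Alternative 2:** The cut is two C–C bonds of ring D, which is built from scratch. Forward, the pyrone A4 is heated at high dilution. The ethynyl ether on the ring C oxygen adds across C3 and C6 of the tethered 5-acyl-2-pyrone, CO2 is lost, and ring D and the macrocycle appear together in the bridge ketone A3.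
- In its favour: the polarization (nucleophilic alkyne terminus to C6 of the pyrone) fixes the para pattern, and loss of CO2 makes the step irreversible. An arene and the macrocycle are formed in one operation with no regiochemical ambiguity; in this respect it is the equal of the chosen plan or better.
- Against it here: aryl ethynyl ethers are delicate and laborious to install on a hindered guaiacol oxygen. The cycloaddition must span an 18-membered transition state at temperatures at which both partners can decay. A3 needs an extra deoxygenation, and again the dibenzofuran must come ready-made.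
- Comparison: in structure it is the more convergent plan. In mechanism both are pericyclic, but this one is intermolecular in character across a long tether, whereas the chosen shift is held together by the N–O bond. In step economy it is longer (dibenzofuran synthesis, pyrone ketone, ynol ether, ketone removal).

**Alternative 3:** The cut is the same ring C oxygen to ring D carbon bond that the chosen plan makes by SNAr, but with CO formally inserted. Forward, the 19-membered aryl benzoate macrolactone A6 is treated with zerovalent nickel from Ni(cod)2 and 3,4-bis(dicyclohexylphosphino)thiophene. Insertion into the acyl C–O bond, loss of CO and C–O reductive elimination give A5, which is the same compound as 19.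
- In its favour: macrolactonization is among the most reliable ring closures. All intermediates stay aromatic, with no stereocentre and no change of oxidation level, and the end game is one demethylation. After the key event it is the better plan by one step.
- Against it here: decarbonylative etherification is established for electron-poor, mostly heteroaryl acyl partners. An electron-rich 4-alkylbenzoate of an ortho-methoxyphenol lies outside that range. The step needs high temperature, CO can poison the nickel, and the reductive elimination has to contract to the more strained ring. The dibenzofuran is again presupposed.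
- Comparison: in structure it is simpler near the end. In mechanism both key steps go beyond demonstrated scope and are equal in that respect, one catalytic and organometallic, the other metal-free. In overall step economy it is longer, because the biaryl problem is left to an unspecified fragment synthesis.

Key step: step 10

Remark on the chemistry: the structures of 14 and 18 were checked (E geometry with N–O syn to C6, ring sizes 20 and 18, same configuration at the carried stereocentre) and need no correction; compounds 12 to 18 are racemic with one enantiomer drawn, the stilbenes 4, 6 and 9 are carried as E/Z mixtures, and 1, 3, 5, 7 and O-(2,4-dinitrophenyl)hydroxylamine are taken as commercial.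

## Route

Step 1
Reactants: 1 [3-(benzyloxy)phenyl]methanol
Product: 2 {[3-(benzyloxy)phenyl]methyl}triphenylphosphonium bromide
Conditions: PPh3·HBr, MeCN, 82 °C
Reagents that add atoms: triphenylphosphine hydrobromide, [Br-].[PH+](c1ccccc1)(c1ccccc1)c1ccccc1
Why: Phosphonium salt formation directly from the benzylic alcohol: the protonated alcohol is displaced by triphenylphosphine, and the aryl benzyl ether tolerates the weakly acidic salt.

Step 2
Reactants: 2 {[3-(benzyloxy)phenyl]methyl}triphenylphosphonium bromide; 3 isovanillin (3-hydroxy-4-methoxybenzaldehyde)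
Product: 4 5-{2-[3-(benzyloxy)phenyl]ethenyl}-2-methoxyphenol (E/Z mixture)
Conditions: KOtBu (2.2 equiv), THF, 0 to 23 °C; then 1 M HCl
Reagents that add atoms: none
Why: Wittig olefination with a semi-stabilized benzylic ylide; the second equivalent of base is consumed by the phenol, whose oxide sits meta to the formyl group and so does not deactivate it by resonance, and the alkene geometry is irrelevant because the bond is hydrogenated later.

Step 3
Reactants: 4 5-{2-[3-(benzyloxy)phenyl]ethenyl}-2-methoxyphenol; 5 4-fluorobenzaldehyde
Product: 6 4-(5-{2-[3-(benzyloxy)phenyl]ethenyl}-2-methoxyphenoxy)benzaldehyde (E/Z mixture)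
Conditions: K2CO3, DMF, 120 °C
Reagents that add atoms: none
Why: Nucleophilic aromatic substitution (addition–elimination through a Meisenheimer adduct) of the para-formyl-activated fluoride by the ring C phenoxide; the product holds a single aldehyde, so the two bridges are told apart by the order of events alone.

Step 4
Reactants: 7 1,3-bis(benzyloxy)-5-(bromomethyl)benzene
Product: 8 {[3,5-bis(benzyloxy)phenyl]methyl}triphenylphosphonium bromide
Conditions: PPh3, toluene, 110 °C
Reagents that add atoms: triphenylphosphine, c1ccc(cc1)P(c1ccccc1)c1ccccc1
Why: SN2 quaternization of triphenylphosphine by a benzylic bromide; the salt should crystallize from the hot solvent.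

Step 5
Reactants: 6 4-(5-{2-[3-(benzyloxy)phenyl]ethenyl}-2-methoxyphenoxy)benzaldehyde; 8 {[3,5-bis(benzyloxy)phenyl]methyl}triphenylphosphonium bromide
Product: 9 1,3-bis(benzyloxy)-5-{2-[4-(5-{2-[3-(benzyloxy)phenyl]ethenyl}-2-methoxyphenoxy)phenyl]ethenyl}benzene (mixture of alkene isomers)
Conditions: KOtBu (1.1 equiv), THF, 0 to 23 °C
Reagents that add atoms: none
Why: Second Wittig olefination on a non-enolizable aryl aldehyde; nothing else in 6 reacts with the ylide or the alkoxide.

Step 6
Reactants: 9 1,3-bis(benzyloxy)-5-{2-[4-(5-{2-[3-(benzyloxy)phenyl]ethenyl}-2-methoxyphenoxy)phenyl]ethenyl}benzene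
Product: 11 5-{2-[4-(5-{2-(3-hydroxyphenyl)ethyl}-2-methoxyphenoxy)phenyl]ethyl}cyclohexane-1,3-dione, via triphenol 10 (not isolated)
Conditions: H2 (1 atm), Pd/C, EtOH–THF, 23 °C; then NaOH (1.1 equiv, aq), H2 (5 atm), 50 °C; then HCl to pH 3
Reagents that add atoms: none
Why: Heterogeneous catalytic hydrogenation first saturates both stilbene bonds and hydrogenolyses the three benzyl ethers to 10; once base is added the resorcinol monoanion, which reacts through its dienone tautomer, should take up two further equivalents and stop at the dione enolate (the classical resorcinol to dihydroresorcinol reduction), a vinylogous carboxylate that resists further reduction, while palladium leaves the phenol, anisole and diaryl ether rings untouched under these mild conditions.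

Step 7
Reactants: 11 5-{2-[4-(5-{2-(3-hydroxyphenyl)ethyl}-2-methoxyphenoxy)phenyl]ethyl}cyclohexane-1,3-dione
Product: 12 rac-5-{2-[4-(5-{2-(3-hydroxyphenyl)ethyl}-2-methoxyphenoxy)phenyl]ethyl}-3-methoxycyclohex-2-en-1-one
Conditions: MeOH, p-TsOH (5 mol %), 3 Å MS, 65 °C
Reagents that add atoms: methanol, CO
Why: Acid-catalysed enol etherification of a vinylogous acid (Fischer-type); the two carbonyls of 11 are equivalent, so a single constitutional isomer forms, C5 becomes a stereocentre without control (racemate), and the phenol is not etherified under these conditions.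

Step 8
Reactants: 12 rac-5-{2-[4-(5-{2-(3-hydroxyphenyl)ethyl}-2-methoxyphenoxy)phenyl]ethyl}-3-methoxycyclohex-2-en-1-one
Product: 13 rac-5-{2-[4-(5-{2-[3-(aminooxy)phenyl]ethyl}-2-methoxyphenoxy)phenyl]ethyl}-3-methoxycyclohex-2-en-1-one
Conditions: NaH (1.05 equiv), DMF, 0 °C; then O-(2,4-dinitrophenyl)hydroxylamine, 0 to 23 °C
Reagents that add atoms: O-(2,4-dinitrophenyl)hydroxylamine, NOc1ccc(cc1[N+](=O)[O-])[N+](=O)[O-]
Why: Electrophilic amination of a phenoxide (SN2 at nitrogen with 2,4-dinitrophenoxide as leaving group); one equivalent of hydride deprotonates only the phenol, and the free aryloxyamine should not condense with the deactivated vinylogous-ester carbonyl without acid, so 13 can be taken on at once as a cold solution.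

Step 9
Reactants: 13 rac-5-{2-[4-(5-{2-[3-(aminooxy)phenyl]ethyl}-2-methoxyphenoxy)phenyl]ethyl}-3-methoxycyclohex-2-en-1-one
Product: 14 rac-(E)-20-membered macrocyclic O-aryl oxime ether of the 3-methoxycyclohex-2-en-1-one (ring B oxygen on nitrogen, N–O syn to the C6 methylene)
Conditions: PPTS (0.3 equiv), 3 Å MS, ClCH2CH2Cl–MeOH (10:1), 50 °C, slow addition to 1 mM
Reagents that add atoms: none
Why: Acid-catalysed oxime ether condensation run as a high-dilution macrocyclization on a strain-free 20-membered ring; the methanol co-solvent makes any exchange at C3 degenerate, the acid is too weak to start the rearrangement, and it equilibrates the C=N geometry towards the E isomer, in which the N–O bond avoids the in-plane C2–H.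

Step 10
Reactants: 14 rac-(E)-20-membered macrocyclic O-aryl oxime ether
Product: 18 rac-1,2-dihydro-asterelin A dimethyl ether, via N-trifluoroacetyl ene-hydroxylamine 15 (not isolated), via ring-contracted phenol N-acylimine 16 (not isolated), via cyclic N,O-aminal 17 (not isolated)
Conditions: LDA (1.1 equiv), THF, −78 °C; (CF3CO)2O (1.2 equiv), −78 to 23 °C; then PPTS (0.2 equiv), 23 °C
Reagents that add atoms: none
Why: Proposed new method: LDA should remove the C6 proton that lies syn to the N–O bond of E-14 (the kinetic, cross-conjugated site of a vinylogous ester, as in the Stork–Danheiser alkylation), and the hard anhydride should acylate the aza-enolate on nitrogen to give 15, a hetero-1,5-diene. A chair-like [3,3] shift then breaks the weak N–O bond and joins C6 (future C9b) to the ring B ortho carbon para to the bridge (future C9a), and tautomerization restores the phenol in 16. The phenol oxygen adds to the acyl imine carbon (future C4a) in a 5-exo-trig closure to the cis-fused aminal 17, and methoxy-assisted ionization with loss of trifluoroacetamide and of the C9b proton closes the furan of 18. The closest known reaction type is the acylation-triggered rearrangement of O-aryl ketoxime ethers to benzofurans, the oxygen counterpart of the Fischer indole synthesis; what is new is the transannular, ring-contracting setting (20 to 18 members) and the base-first generation of the enamide on an enone oxime ether. No stereocentre is created that survives: the sp3 centres at C9b and C4a of 16 and 17 vanish on elimination, and C1 is carried through unchanged as the racemate. Site selectivity on ring A rests on the syn-directed kinetic deprotonation, which places the enamide at C6 and not in the vinylogous position, while C2 is vinylic and cannot carry it. Site selectivity on ring B rests on the bridge, which shields the ortho carbon next to it and would force a tighter 16-membered ring if that carbon were attacked.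

Step 11
Reactants: 18 rac-1,2-dihydro-asterelin A dimethyl ether
Product: 19 asterelin A dimethyl ether
Conditions: DDQ (1.05 equiv), toluene, 0 to 23 °C
Reagents that add atoms: none
Why: Quinone dehydrogenation: hydride abstraction from C1 gives a cation stabilized by the furan and the methoxy group, and loss of a C2 proton aromatizes ring A and erases the stereocentre; this should be far faster than oxidation of the bibenzyl methylenes.

Step 12
Reactants: 19 asterelin A dimethyl ether
Product: 20 asterelin A
Conditions: BBr3 (6 equiv), CH2Cl2, −78 to 23 °C; then H2O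
Reagents that add atoms: none
Why: Lewis-acid cleavage of aryl methyl ethers (boron complexation, then SN2 attack of bromide on methyl); the diaryl ether and the furan have only sp2 C–O bonds and should not be cleaved.

## Compound list

1 | [3-(benzyloxy)phenyl]methanol | OCc1cccc(OCc2ccccc2)c1 | starting material
2 | {[3-(benzyloxy)phenyl]methyl}triphenylphosphonium bromide | [Br-].[P+](Cc1cccc(OCc2ccccc2)c1)(c1ccccc1)(c1ccccc1)c1ccccc1 | intermediate
3 | isovanillin | COc1ccc(C=O)cc1O | starting material
4 | 5-{2-[3-(benzyloxy)phenyl]ethenyl}-2-methoxyphenol (E/Z mixture) | COc1ccc(C=Cc2cccc(OCc3ccccc3)c2)cc1O | intermediate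
5 | 4-fluorobenzaldehyde | O=Cc1ccc(F)cc1 | starting material
6 | 4-(5-{2-[3-(benzyloxy)phenyl]ethenyl}-2-methoxyphenoxy)benzaldehyde (E/Z mixture) | COc1ccc(C=Cc2cccc(OCc3ccccc3)c2)cc1Oc1ccc(C=O)cc1 | intermediate
7 | 1,3-bis(benzyloxy)-5-(bromomethyl)benzene | BrCc1cc(OCc2ccccc2)cc(OCc2ccccc2)c1 | starting material
8 | {[3,5-bis(benzyloxy)phenyl]methyl}triphenylphosphonium bromide | [Br-].[P+](Cc1cc(OCc2ccccc2)cc(OCc2ccccc2)c1)(c1ccccc1)(c1ccccc1)c1ccccc1 | intermediate
9 | 1,3-bis(benzyloxy)-5-{2-[4-(5-{2-[3-(benzyloxy)phenyl]ethenyl}-2-methoxyphenoxy)phenyl]ethenyl}benzene (alkene isomers) | COc1ccc(C=Cc2cccc(OCc3ccccc3)c2)cc1Oc1ccc(C=Cc2cc(OCc3ccccc3)cc(OCc3ccccc3)c2)cc1 | intermediate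
10 | 5-{2-[4-(5-{2-(3-hydroxyphenyl)ethyl}-2-methoxyphenoxy)phenyl]ethyl}benzene-1,3-diol (not isolated) | COc1ccc(CCc2cccc(O)c2)cc1Oc1ccc(CCc2cc(O)cc(O)c2)cc1 | intermediate
11 | 5-{2-[4-(5-{2-(3-hydroxyphenyl)ethyl}-2-methoxyphenoxy)phenyl]ethyl}cyclohexane-1,3-dione | COc1ccc(CCc2cccc(O)c2)cc1Oc1ccc(CCC2CC(=O)CC(=O)C2)cc1 | intermediate
12 | rac-5-{2-[4-(5-{2-(3-hydroxyphenyl)ethyl}-2-methoxyphenoxy)phenyl]ethyl}-3-methoxycyclohex-2-en-1-one (one enantiomer drawn) | COC1=CC(=O)C[C@@H](CCc2ccc(cc2)Oc2cc(CCc3cccc(O)c3)ccc2OC)C1 | intermediate
13 | rac-5-{2-[4-(5-{2-[3-(aminooxy)phenyl]ethyl}-2-methoxyphenoxy)phenyl]ethyl}-3-methoxycyclohex-2-en-1-one (one enantiomer drawn) | COC1=CC(=O)C[C@@H](CCc2ccc(cc2)Oc2cc(CCc3cccc(ON)c3)ccc2OC)C1 | intermediate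
14 | rac-(E)-20-membered macrocyclic O-aryl oxime ether of the 3-methoxycyclohexenone (one enantiomer drawn) | COC1=C/C2=N/Oc3cc(ccc3)CCc3ccc(OC)c(c3)Oc3ccc(cc3)CC[C@@H](C1)C2 | intermediate
15 | rac-N-trifluoroacetyl ene-hydroxylamine (C6=C1 enamide of 14, not isolated) | COC1=CC2=C[C@H](C1)CCc1ccc(cc1)Oc1cc(ccc1OC)CCc1cccc(c1)ON2C(=O)C(F)(F)F | intermediate
16 | ring-contracted phenol N-trifluoroacetyl imine (18-membered; new benzylic centre undefined, not isolated) | COC1=CC(=NC(=O)C(F)(F)F)C2[C@H](C1)CCc1ccc(cc1)Oc1cc(ccc1OC)CCc1ccc2c(O)c1 | intermediate
17 | cis-fused cyclic N,O-aminal, 4a-(trifluoroacetamido)-1,2,4a,9b-tetrahydrodibenzofuran macrocycle (not isolated) | COC1=CC2(NC(=O)C(F)(F)F)Oc3cc4ccc3C2[C@H](C1)CCc1ccc(cc1)Oc1cc(ccc1OC)CC4 | intermediate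
18 | rac-1,2-dihydro-asterelin A dimethyl ether (one enantiomer drawn) | COC1=Cc2oc3cc4ccc3c2[C@H](C1)CCc1ccc(cc1)Oc1cc(ccc1OC)CC4 | intermediate
19 | asterelin A dimethyl ether | COc1cc2c3c(c1)oc1cc(ccc13)CCc1ccc(OC)c(c1)Oc1ccc(cc1)CC2 | intermediate
20 | asterelin A | Oc1cc2c3c(c1)oc1cc(ccc13)CCc1ccc(O)c(c1)Oc1ccc(cc1)CC2 | target

## Step count and least certain steps

Total: 12 steps. Longest linear sequence: 11 steps (steps 1, 2, 3, 5, 6, 7, 8, 9, 10, 11, 12); step 4 is the side branch.

**Step 10 (key step).**
- What may go wrong: deprotonation at the vinylogous position, which would lead to bond formation at the wrong ring A carbon; acylation of the aza-enolate on carbon instead of nitrogen; N–O cleavage without C–C bond formation if the transannular chair cannot be reached; incomplete loss of trifluoroacetamide. A Z oxime ether would be deprotonated elsewhere.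
- Fallback, from 4 back to 19: the sigmatropic step is moved to an open chain, where it is the established benzofuran synthesis from an intermolecularly assembled O-aryl oxime ether, and the 18-membered ring is closed afterwards by a McMurry coupling.
 - 4 and methyl 4-fluorobenzoate (K2CO3, DMSO, 130 °C) give methyl 4-(5-{2-[3-(benzyloxy)phenyl]ethenyl}-2-methoxyphenoxy)benzoate F1.
 - Hydrogenation (H2, Pd/C) gives the phenol methyl 4-{5-[2-(3-hydroxyphenyl)ethyl]-2-methoxyphenoxy}benzoate F2, and amination as in step 8 gives the aryloxyamine F3.
 - Ethyl 3-methoxy-5-oxocyclohex-3-ene-1-carboxylate F4 is made from commercial ethyl 3,5-dioxocyclohexane-1-carboxylate with trimethylsilyldiazomethane; condensation of F3 with F4 (PPTS, MeOH) gives the open-chain E oxime ether F5.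
 - Trifluoroacetic anhydride and 4-(dimethylamino)pyridine in CH2Cl2 give the 1,2-dihydrodibenzofuran ester F6, and DDQ gives the dibenzofuran diester F7.
 - LiAlH4 gives the diol F8, MnO2 the dialdehyde F9, and TiCl4/Zn in THF at high dilution the macrocyclic stilbene F10; H2, Pd/C then gives 19.

**Step 9.**
- What may go wrong: oligomerization in place of ring closure; attack of nitrogen at C3 with loss of methanol instead of condensation at the carbonyl; hydrolysis of the enol ether by the water released; formation of the Z isomer.
- Fallback, from 13 back to 14: the ring is closed on purpose at C3. Acetic acid (cat.) in toluene at 60 °C and high dilution gives, by addition–elimination, the macrocyclic N-aryloxy enaminone (vinylogous hydroxamate) F11. O-Methylation of its carbonyl oxygen with trimethyloxonium tetrafluoroborate in CH2Cl2, then deprotonation with 1,8-bis(dimethylamino)naphthalene, gives 14.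

**Step 6.**
- What may go wrong: reduction of ring A running past the dione or stalling before it; slow hydrogenation of the ring B phenoxide; poisoning of the catalyst by phosphorus residues.
- Fallback, from 6 back to 11: ring A is built by annulation instead of reduction.
 - 6 and (triphenylphosphoranylidene)acetaldehyde (toluene, 80 °C) give the enal F12; 1-(triphenylphosphoranylidene)propan-2-one then gives the dienone F13.
 - Diethyl malonate and NaOEt in EtOH (Michael addition at the beta-carbon, then Dieckmann-type Claisen closure) give the keto ester F14; aqueous KOH, then HCl with heating, give the 5-alkenyl dione F15.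
 - Neutral hydrogenation (H2, Pd/C) saturates all three alkenes and removes the benzyl group to give 11.

**Step 8.**
- What may go wrong: transfer of the dinitrophenyl group instead of the amino group (substitution at the aromatic carbon of the reagent); low conversion; self-condensation of the product on concentration.
- Fallback, from 12 back to 13: the N–O bond is made by copper-mediated coupling.
 - Tf2O and pyridine give the aryl triflate F16.
 - Pd(OAc)2, XPhos, B2(OH)4 and KOAc in EtOH at 80 °C give the arylboronic acid F17.
 - Chan–Lam coupling with N-hydroxyphthalimide (Cu(OAc)2, pyridine, 4 Å MS, ClCH2CH2Cl, air) gives the N-aryloxyphthalimide F18.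
 - N2H4·H2O (1.1 equiv) in CH2Cl2–MeOH at 0 °C releases 13.

## Further compounds

F1 | step 10 | methyl 4-(5-{2-[3-(benzyloxy)phenyl]ethenyl}-2-methoxyphenoxy)benzoate | COC(=O)c1ccc(cc1)Oc1cc(C=Cc2cccc(OCc3ccccc3)c2)ccc1OC
F2 | step 10 | methyl 4-{5-[2-(3-hydroxyphenyl)ethyl]-2-methoxyphenoxy}benzoate | COC(=O)c1ccc(cc1)Oc1cc(CCc2cccc(O)c2)ccc1OC
F3 | step 10 | methyl 4-(5-{2-[3-(aminooxy)phenyl]ethyl}-2-methoxyphenoxy)benzoate | COC(=O)c1ccc(cc1)Oc1cc(CCc2cccc(ON)c2)ccc1OC
F4 | step 10 | rac-ethyl 3-methoxy-5-oxocyclohex-3-ene-1-carboxylate | CCOC(=O)C1CC(OC)=CC(=O)C1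
F5 | step 10 | rac-ethyl (E)-3-methoxy-5-{[3-(2-{4-methoxy-3-[4-(methoxycarbonyl)phenoxy]phenyl}ethyl)phenoxy]imino}cyclohex-3-ene-1-carboxylate | CCOC(=O)C1CC(OC)=C/C(=N/Oc2cccc(CCc3ccc(OC)c(Oc4ccc(cc4)C(=O)OC)c3)c2)C1
F6 | step 10 | rac-ethyl 3-methoxy-7-(2-{4-methoxy-3-[4-(methoxycarbonyl)phenoxy]phenyl}ethyl)-1,2-dihydrodibenzofuran-1-carboxylate | CCOC(=O)C1CC(OC)=Cc2oc3cc(CCc4ccc(OC)c(Oc5ccc(cc5)C(=O)OC)c4)ccc3c12
F7 | step 10 | ethyl 3-methoxy-7-(2-{4-methoxy-3-[4-(methoxycarbonyl)phenoxy]phenyl}ethyl)dibenzofuran-1-carboxylate | CCOC(=O)c1cc(OC)cc2oc3cc(CCc4ccc(OC)c(Oc5ccc(cc5)C(=O)OC)c4)ccc3c12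
F8 | step 10 | [7-(2-{3-[4-(hydroxymethyl)phenoxy]-4-methoxyphenyl}ethyl)-3-methoxydibenzofuran-1-yl]methanol | OCc1cc(OC)cc2oc3cc(CCc4ccc(OC)c(Oc5ccc(CO)cc5)c4)ccc3c12
F9 | step 10 | 7-{2-[3-(4-formylphenoxy)-4-methoxyphenyl]ethyl}-3-methoxydibenzofuran-1-carbaldehyde | O=Cc1cc(OC)cc2oc3cc(CCc4ccc(OC)c(Oc5ccc(C=O)cc5)c4)ccc3c12
F10 | step 10 | macrocyclic stilbene, asterelin A dimethyl ether with a C=C in the ring A to ring D bridge | COc1cc2c3c(c1)oc1cc(ccc13)CCc1ccc(OC)c(c1)Oc1ccc(cc1)C=C2
F11 | step 9 | rac-20-membered macrocyclic 3-(aryloxyamino)cyclohex-2-en-1-one (vinylogous hydroxamate) | O=C1C=C2C[C@H](C1)CCc1ccc(cc1)Oc1cc(ccc1OC)CCc1cccc(c1)ON2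
F12 | step 6 | (E)-3-[4-(5-{2-[3-(benzyloxy)phenyl]ethenyl}-2-methoxyphenoxy)phenyl]prop-2-enal | COc1ccc(C=Cc2cccc(OCc3ccccc3)c2)cc1Oc1ccc(/C=C/C=O)cc1
F13 | step 6 | (3E,5E)-6-[4-(5-{2-[3-(benzyloxy)phenyl]ethenyl}-2-methoxyphenoxy)phenyl]hexa-3,5-dien-2-one | COc1ccc(C=Cc2cccc(OCc3ccccc3)c2)cc1Oc1ccc(/C=C/C=C/C(C)=O)cc1
F14 | step 6 | ethyl 6-{(E)-2-[4-(5-{2-[3-(benzyloxy)phenyl]ethenyl}-2-methoxyphenoxy)phenyl]ethenyl}-2,4-dioxocyclohexane-1-carboxylate | CCOC(=O)C1C(=O)CC(=O)CC1/C=C/c1ccc(Oc2cc(C=Cc3cccc(OCc4ccccc4)c3)ccc2OC)cc1
F15 | step 6 | 5-{(E)-2-[4-(5-{2-[3-(benzyloxy)phenyl]ethenyl}-2-methoxyphenoxy)phenyl]ethenyl}cyclohexane-1,3-dione | O=C1CC(=O)CC(C1)/C=C/c1ccc(Oc2cc(C=Cc3cccc(OCc4ccccc4)c3)ccc2OC)cc1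
F16 | step 8 | rac-aryl triflate of 12 (ring B oxygen) | COC1=CC(=O)C[C@@H](CCc2ccc(cc2)Oc2cc(CCc3cccc(OS(=O)(=O)C(F)(F)F)c3)ccc2OC)C1
F17 | step 8 | rac-ring B boronic acid corresponding to 12 | COC1=CC(=O)C[C@@H](CCc2ccc(cc2)Oc2cc(CCc3cccc(B(O)O)c3)ccc2OC)C1
F18 | step 8 | rac-N-aryloxyphthalimide corresponding to 13 | COC1=CC(=O)C[C@@H](CCc2ccc(cc2)Oc2cc(CCc3cccc(ON4C(=O)c5ccccc5C4=O)c3)ccc2OC)C1
A1 | alternative 1 | halogenated asterelin A 3-O-methyl ether (Br on ring C, two Cl on ring D) | COc1cc2c3c(c1)oc1cc(ccc13)CCc1cc(Br)c(O)c(c1)Oc1c(Cl)cc(cc1Cl)CC2
A2 | alternative 1 | 1-[2-(3,5-dichloro-4-hydroxyphenyl)ethyl]-7-[2-(3,5-dibromo-4-hydroxyphenyl)ethyl]-3-methoxydibenzofuran | COc1cc(CCc4cc(Cl)c(O)c(Cl)c4)c2c(c1)oc1cc(CCc3cc(Br)c(O)c(Br)c3)ccc12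
A3 | alternative 2 | bridge ketone of asterelin A dimethyl ether | COc1cc2c3c(c1)oc1cc(ccc13)CCc1ccc(OC)c(c1)Oc1ccc(cc1)C(=O)C2
A4 | alternative 2 | 5-[2-(7-{2-[3-(ethynyloxy)-4-methoxyphenyl]ethyl}-3-methoxydibenzofuran-1-yl)acetyl]-2H-pyran-2-one | COc1cc(CC(=O)c4ccc(=O)oc4)c2c(c1)oc1cc(CCc3ccc(OC)c(OC#C)c3)ccc12
A5 | alternative 3 | asterelin A dimethyl ether (identical with 19) | COc1cc2c3c(c1)oc1cc(ccc13)CCc1ccc(OC)c(c1)Oc1ccc(cc1)CC2
A6 | alternative 3 | 19-membered aryl benzoate macrolactone (ring C oxygen acylated by the ring D carboxyl) | COc1cc2c3c(c1)oc1cc(ccc13)CCc1ccc(OC)c(c1)OC(=O)c1ccc(cc1)CC2
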